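| setting | ash | elm | Monday's | Wednesday's |
|---|---|---|---|---|
| substrate | 7 mM | 11 mM | 5.0 mM | 5.0 mM |
| gas | 0.78 mM (held) | 0.78 mM (held) | 0.78 mM (held) | 0.78 mM (held) |
| temperature | 99 °C | 107 °C | 110 °C | 95 °C |
| remark | run made earlier | run made earlier |  |  |
| time |  |  | 2.5 min | 2.5 min |

- ash (time / min: target / %): 0.250: 67.3; 0.333: 63.4; 0.500: 61.5; 0.833: 52.1; 1.33: 40.2; 2.50: 27.4
- elm (time / s: target / %): 15.0: 47.0; 30.0: 38.1; 50.0: 28.2; 60.0: 24.4; 80.0: 17.6; 90.0: 14.0

(each reading ± 1 percentage point)

- at the start none of reagent is dissolved
- the numbers in the tables scatter by 1 percentage point (one standard deviation)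
- candidate steps: substrate <-> other conformer; substrate + reagent <-> target; reagent + other conformer -> isomer of the product; gas <-> reagent
- in a conversion other conformer counts as not yet reacted

1. which flask leads in amount of target, in percent of the substrate charged ("all alike" within 1.5 percentage points) (Monday's / Wednesday's / all alike)
2. how much target is there at the end, in percent of the substrate charged: Monday's
3. how much target is there at the end, in percent of the substrate charged: Wednesday's

- I started from the target left at the last readings: 27.4 % of the substrate charged after 2.50 min in the ash run, and 14.0 % after 90.0 s in the elm run.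
- The first instants: no reagent is dissolved at the start, so gas has to cross over before substrate and reagent can form target. The first reading of the ash run, at 0.250 min, already stood at 67.3 %, the highest of that run, so I treated the loading as finished by then and took target as the resting state.
- The middle: in both the ash and the elm run target then fell nearly straight on a logarithmic axis, which I read as a first-order decay. I read it as target going back to substrate and leaking through other conformer to isomer of the product. I named the slope d, the decades of target lost per minute, one decade being one unit of the common logarithm. The readings gave 0.173 /min for ash at 99 °C and 0.421 /min for elm at 107 °C.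
- My rule was g, the decades by which d rises per kelvin with the gas held at 0.78 mM, 0.0481 /K. The ash and elm runs differ in charge as well as in temperature, and I assumed that the charge does not matter.
- The end: g gave d = 0.586 /min for Monday's and 0.111 /min for Wednesday's, so I expected Monday's to shed more, 1.47 decades in 2.5 min against 0.278.
- Running the lines back to zero time gave intercepts, which are reckoned levels and not amounts that stood in a flask, of 74.4 % for ash and 59.9 % for elm. Carrying these logarithmically to each temperature, I reckoned 1.89 % for Monday's and 43.7 % for Wednesday's.
- The forecast, slightly different from my reckoning, said 2.2 % for Monday's and 43 % for Wednesday's, with Wednesday's leading, on the ground that “The target appears within seconds, then falls first-order”.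
- The simulation gave 2.42 % for Monday's and 40.6 % for Wednesday's, so Wednesday's led, as forecast. Left until 25.0 min, Wednesday's holds 0.117 %; carrying its end value forward at the d obtained from g gave me 0.127 %.

    substrate ⇌ other conformer (K = 0.643, k = 0.105 /s, Ea = 87.0 kJ/mol, ΔH = −90.0 kJ/mol)
    substrate + reagent ⇌ target (K = 4300 /M, k = 828 /M/s, Ea = 56.0 kJ/mol, ΔH = −50.0 kJ/mol)
    reagent + other conformer → isomer of the product (k = 55500 /M/s, Ea = 16.0 kJ/mol)
    gas ⇌ reagent, rate k4*(csat - [reagent]) (kL = 3.19 /s)
    (constants at 110 °C)

- For the neighbour at 80 °C, with Wednesday's charge and time, g gave d = 0.0212 /min, which is 0.0530 decades, or 11.5 % of the target lost in 2.5 min. The simulated flask ends with target at 77.9 % and isomer of the product at 16.3 %.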